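Time is the first thing to ask of this flask: how many powers of ten of it do you have to spare?

all flasks: substrate 0.050 M; catalyst 7.5 mM
- birch: the very flask that is asked about, followed so far
- flask: time 8.0 min

- birch (time / s: target / %, isomer of the product / %): 10.0: 18.2, 13.2; 20.0: 22.9, 18.2; 30.0: 24.7, 18.8; 50.0: 25.5, 20.7; 80.0: 26.2, 20.4; 90.0: 25.6, 21.0

(scatter of a reading: 0.5 percentage points)

- candidate steps: substrate + catalyst <-> target + catalyst; target + catalyst <-> isomer of the product + catalyst; isomer of the product + catalyst <-> substrate + catalyst

- ratio of target to isomer of the product at 0.25 s
- ratio of target to isomer of the product at 8.0 min
- which of target and isomer of the product there is more of at 8.0 min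

Open a ledger in percent of the substrate charged, your limiting reagent, and take the mean of the last three birch readings as closing entries. The target holds 25.8% and the isomer of the product 20.7%, so the remaining 53.5% you book as substrate. The catalyst stands on both sides of every candidate step, so it takes no entry.

Now the clock. In the birch run the target falls short of its closing entry by 7.6 percentage points at 10.0 s and 2.9 points at 20.0 s, which gives a relaxation time of 10.3 s. Against 8.0 min that leaves 1.67 powers of ten. This margin, the base-ten logarithm of the asked time over the relaxation time, is large, and because the relaxation time is far shorter than the asked time, I close the books there at the plateau: [target]/[isomer of the product] = 1.24, target ahead, which is thermodynamic control. At 0.25 s the margin is −1.61, before any reading, so I take the earliest ratio, 1.38, as my estimate.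

The forecast gives 1.25 with target ahead at 8.0 min, and at 0.25 s gives 1.5, higher than my estimate, adding: “This is poorly constrained”.

The flask gives 1.36 at 0.25 s and 1.27 at 8.0 min, with 25.5% target against 20.2% isomer of the product.

    substrate + catalyst ⇌ target + catalyst, rate k1*[substrate]*[catalyst] forward; the back reaction follows from the equilibrium constant (K = 0.470, k = 4.20 /M/s)
    target + catalyst ⇌ isomer of the product + catalyst, rate k2*[catalyst]*[target] forward; the back reaction follows from the equilibrium constant (K = 0.790, k = 1.20 /M/s)
    isomer of the product + catalyst ⇌ substrate + catalyst, rate k3*[catalyst]*[isomer of the product] forward; the back reaction follows from the equilibrium constant (k = 8.30 /M/s)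

Every rate there is proportional to [catalyst]. The neighbouring flask has 0.0019 M of catalyst, a quarter of the charge here, so the relaxation time I read from the scattered birch readings scales to an estimate of 40.7 s for that flask and an estimated margin of 1.07, with the asked time still longer than that estimate. That neighbouring flask ends at a ratio of 1.27, with 25.5% target and 20.2% isomer of the product.

The earlier runs and the new flask were generated by integration from invented constants; noise was put on by code.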